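The core is numbered as a benzofuran (O1, C2, C3, C3a, C4–C7, C7a). Ring A is the dihydrofuran and ring B the cyclohexadiene. In the monocyclic intermediates C3a and C7a are furan C4 and C5.
Retrosynthetic cuts, in order: silyl groups; C4=C5 (enol ether RCM); C6–C7 (syn aldol with acrolein); C7–C(acyl) (vinylogous aldol of the C7a methyl group, later oxidised); aryl–CO2Me (carbonylation of ArBr); C4=CH2 (ester methylenation); one CH3–C bond of the carbinol; C2–C3 together with O1–C2 ([4+1]); C3=C3a (Knoevenagel).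
Enabling feature: O1–C7a=C3a–C4 is the O-alkylated enol of a β-keto ester, C3 is the benzylic β-carbon of its arylidene derivative, and the CMe2OH group on C2 is an acetyl group plus one methyl. C2 can therefore arrive as a one-carbon unit that is first a nucleophile toward C3 and then an electrophile toward O1, that is, as an acetyl-stabilised ammonium ylide.
Forward order: ring A closes first (step 3), the chain at C7 is grown, the ester carbon becomes C4 and keeps its OMe group, and ring B closes last (step 11).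
Stereochemistry: C3 comes from the cinchona-derived ammonium group and C2 is set trans to C3 by the SN2 closure. C6/C7 syn comes from a Z-boron enolate in a chair transition state, with the absolute sense set by isopinocampheyl ligands.

Key step: step 3

Assumption: the sense of induction of the cinchona amine (step 3) and of the Ipc ligands (step 10) cannot be derived with certainty for these substrates. 9-O-methylquinidine and (−)-Ipc2BOTf are written, and 9-O-methylquinine or the (+)-antipode would be taken if the first run shows the opposite sense.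

Step 1
Reactants: 1 5-bromo-2-hydroxybenzaldehyde
Product: 2 5-bromo-2-(triisopropylsilyloxy)benzaldehyde
Conditions: TIPSCl, imidazole, DMF, rt
Reagents that add atoms: triisopropylsilyl chloride, CC(C)[Si](Cl)(C(C)C)C(C)C
Why: Standard imidazole-promoted silylation of a phenol, which prevents coumarin formation in step 2 and uses a TIPS ether because it must later survive carbonate, Grignard, amide base and warm methanol/Et3N.

Step 2
Reactants: 2 5-bromo-2-(triisopropylsilyloxy)benzaldehyde; 3 methyl acetoacetate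
Product: 4 methyl (Z)-2-[5-bromo-2-(triisopropylsilyloxy)benzylidene]-3-oxobutanoate
Conditions: piperidine (cat.), AcOH (cat.), toluene, 4 Å molecular sieves, 40 °C
Reagents that add atoms: none
Why: Knoevenagel condensation of an aromatic aldehyde with a β-keto ester, which should favour the Z isomer (aryl cis to the ester), although the geometry has no consequence for step 3.

Step 3
Reactants: 4 methyl (Z)-2-[5-bromo-2-(triisopropylsilyloxy)benzylidene]-3-oxobutanoate; 5 chloroacetone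
Product: 7 methyl (2R,3R)-2-acetyl-3-[5-bromo-2-(triisopropylsilyloxy)phenyl]-5-methyl-2,3-dihydrofuran-4-carboxylate, via N-acetonyl-9-O-methylquinidinium chloride 6 (not isolated)
Conditions: 9-O-methylquinidine (20 mol %), Cs2CO3, MeCN, 0 °C to rt
Reagents that add atoms: none
Why: The quinuclidine nitrogen of the amine is alkylated by 5 to salt 6 and Cs2CO3 turns 6 into the acetyl-stabilised ammonium ylide, whose carbon (later C2) adds to the benzylic β-carbon of the doubly activated alkene 4 (later C3); the oxygen of the resulting acetyl enolate (later O1) then displaces the ammonium group from C2 and sets the amine free for the next turnover. The closest known reaction type is the Michael-initiated ring closure, a formal [4+1] annulation, of pyridinium, sulfonium and ammonium ylides with alkylidene 1,3-dicarbonyl compounds to trans-2,3-dihydrofurans, which has also been run with cinchona-derived ammonium ylides. Ring A closes by a 5-exo-tet O-alkylation with inversion at C2. C3 is controlled by the chiral ammonium group, which shields one face of the ylide and thereby selects the alkene face that is attacked, and C2 is controlled by C3, because the antiperiplanar displacement proceeds from the rotamer that keeps the acetyl and aryl groups apart and because carbonate can epimerise the acidic C2–H toward the more stable trans isomer. The step needs O- instead of C-alkylation (no cyclopropane) and closure through the ketone instead of the ester oxygen; the delocalised β-keto ester enolate prefers the strain-free five-membered ring, and closure through the acetyl oxygen leaves the ester conjugated as a vinylogous carbonate. The alkene geometry of 4 is lost in the enolate, so an E/Z mixture is acceptable.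

Step 4
Reactants: 7 methyl (2R,3R)-2-acetyl-3-[5-bromo-2-(triisopropylsilyloxy)phenyl]-5-methyl-2,3-dihydrofuran-4-carboxylate
Product: 8 methyl (2R,3R)-3-[5-bromo-2-(triisopropylsilyloxy)phenyl]-2-(2-hydroxypropan-2-yl)-5-methyl-2,3-dihydrofuran-4-carboxylate
Conditions: MeMgBr, CeCl3, THF, −78 °C
Reagents that add atoms: methylmagnesium bromide, C[Mg]Br
Why: Cerium-assisted Grignard 1,2-addition to the only reactive carbonyl group, since the ester is a hindered vinylogous carbonate; the low basicity of the reagent spares C2–H and no new stereocentre is created.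

Step 5
Reactants: 8 methyl (2R,3R)-3-[5-bromo-2-(triisopropylsilyloxy)phenyl]-2-(2-hydroxypropan-2-yl)-5-methyl-2,3-dihydrofuran-4-carboxylate
Product: 9 methyl (2R,3R)-3-[5-bromo-2-(triisopropylsilyloxy)phenyl]-5-methyl-2-[2-(triethylsilyloxy)propan-2-yl]-2,3-dihydrofuran-4-carboxylate
Conditions: TESOTf, 2,6-lutidine, CH2Cl2, 0 °C
Reagents that add atoms: triethylsilyl triflate, CC[Si](CC)(CC)OS(=O)(=O)C(F)(F)F
Why: Silyl triflate/lutidine silylation is the usual way to cap a hindered tertiary alcohol, which would otherwise consume LDA, Cp2TiMe2 and the boron triflate in later steps.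

Step 6
Reactants: 9 methyl (2R,3R)-3-[5-bromo-2-(triisopropylsilyloxy)phenyl]-5-methyl-2-[2-(triethylsilyloxy)propan-2-yl]-2,3-dihydrofuran-4-carboxylate; 10 3-phenylpropanal
Product: 13 methyl (2R,3R)-3-[5-bromo-2-(triisopropylsilyloxy)phenyl]-5-[4-phenyl-2-(trimethylsilyloxy)butyl]-2-[2-(triethylsilyloxy)propan-2-yl]-2,3-dihydrofuran-4-carboxylate (both epimers at the side-chain carbinol carbon), via lithium dienolate 11 (not isolated), via lithium aldolate 12 (not isolated)
Conditions: LDA, THF, −78 °C; 10; then TMSCl, −78 to −20 °C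
Reagents that add atoms: trimethylsilyl chloride, C[Si](C)(C)Cl
Why: Vinylogous aldol reaction of a β-alkoxyacrylate, in which LDA removes a γ-proton from the C7a methyl group, dienolate 11 reacts at its open γ-carbon C7 because the α-carbon C3a is fully substituted and screened by the C3 aryl group, and TMSCl traps aldolate 12 before it can lactonise onto the cis-placed ester, the new carbinol centre being uncontrolled and erased in step 9.

Step 7
Reactants: 13 methyl (2R,3R)-3-[5-bromo-2-(triisopropylsilyloxy)phenyl]-5-[4-phenyl-2-(trimethylsilyloxy)butyl]-2-[2-(triethylsilyloxy)propan-2-yl]-2,3-dihydrofuran-4-carboxylate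
Product: 14 (2R,3R)-3-[5-bromo-2-(triisopropylsilyloxy)phenyl]-4-(1-methoxyvinyl)-5-[4-phenyl-2-(trimethylsilyloxy)butyl]-2-[2-(triethylsilyloxy)propan-2-yl]-2,3-dihydrofuran
Conditions: Cp2TiMe2, toluene, 75 °C, dark
Reagents that add atoms: dimethyltitanocene, C[Ti+2]C.[cH-]1cccc1.[cH-]1cccc1
Why: Petasis methylenation turns the ester carbonyl group into a methyl enol ether through an oxatitanacyclobutane and so keeps the OMe group that becomes C4–OMe; it is placed here because the molecule contains neither a ketone nor the aryl ester at this point.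

Step 8
Reactants: 14 (2R,3R)-3-[5-bromo-2-(triisopropylsilyloxy)phenyl]-4-(1-methoxyvinyl)-5-[4-phenyl-2-(trimethylsilyloxy)butyl]-2-[2-(triethylsilyloxy)propan-2-yl]-2,3-dihydrofuran
Product: 16 methyl 3-{(2R,3R)-5-(2-hydroxy-4-phenylbutyl)-4-(1-methoxyvinyl)-2-[2-(triethylsilyloxy)propan-2-yl]-2,3-dihydrofuran-3-yl}-4-(triisopropylsilyloxy)benzoate (both carbinol epimers), via aryl ester TMS ether 15 (not isolated)
Conditions: Pd(OAc)2, Xantphos, CO (1 atm), Et3N, MeOH, toluene, 70 °C; then K2CO3 (cat.), MeOH, 0 °C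
Reagents that add atoms: carbon monoxide, [C-]#[O+]; methanol, CO
Why: Palladium-catalysed alkoxycarbonylation of an aryl bromide (oxidative addition to zerovalent palladium, CO insertion, methanolysis) runs in basic medium that spares the acid-labile methoxydiene, and the following carbonate-catalysed methanolysis removes only the unhindered TMS ether while the tertiary TES and aryl TIPS ethers remain.

Step 9
Reactants: 16 methyl 3-{(2R,3R)-5-(2-hydroxy-4-phenylbutyl)-4-(1-methoxyvinyl)-2-[2-(triethylsilyloxy)propan-2-yl]-2,3-dihydrofuran-3-yl}-4-(triisopropylsilyloxy)benzoate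
Product: 17 methyl 3-{(2R,3R)-4-(1-methoxyvinyl)-5-(2-oxo-4-phenylbutyl)-2-[2-(triethylsilyloxy)propan-2-yl]-2,3-dihydrofuran-3-yl}-4-(triisopropylsilyloxy)benzoate
Conditions: n-Pr4N[RuO4] (5 mol %), NMO, 4 Å molecular sieves, CH2Cl2, 0 °C to rt
Reagents that add atoms: none
Why: The Ley–Griffith oxidation is neutral and non-electrophilic, so both carbinol epimers should converge on one ketone without hydrolysis of the dienol ether or migration of the C3a=C7a double bond into conjugation.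

Step 10
Reactants: 17 methyl 3-{(2R,3R)-4-(1-methoxyvinyl)-5-(2-oxo-4-phenylbutyl)-2-[2-(triethylsilyloxy)propan-2-yl]-2,3-dihydrofuran-3-yl}-4-(triisopropylsilyloxy)benzoate; 18 acrolein
Product: 21 methyl 3-{(2R,3R)-5-[(3R,4R)-3-hydroxy-5-oxo-7-phenylhept-1-en-4-yl]-4-(1-methoxyvinyl)-2-[2-(triethylsilyloxy)propan-2-yl]-2,3-dihydrofuran-3-yl}-4-(triisopropylsilyloxy)benzoate, via Z-boron enolate 19 (not isolated), via boron aldolate 20 (not isolated)
Conditions: iPr2NEt, then (−)-Ipc2BOTf, CH2Cl2, −78 °C; 18, −78 to −20 °C; MeOH, pH 7 buffer, H2O2, 0 °C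
Reagents that add atoms: none
Why: Boron-mediated aldol reaction in which the triflate/hindered amine pair should enolise toward the more acidic allylic C7–H to give the Z-enolate 19, the chair Zimmerman–Traxler transition state with 18 gives the 6,7-syn adduct (OH and acyl group cis in the later ring B), and the isopinocampheyl ligands, not the remote C2/C3 centres, choose the enolate face that leads to (6R,7R).

Step 11
Reactants: 21 methyl 3-{(2R,3R)-5-[(3R,4R)-3-hydroxy-5-oxo-7-phenylhept-1-en-4-yl]-4-(1-methoxyvinyl)-2-[2-(triethylsilyloxy)propan-2-yl]-2,3-dihydrofuran-3-yl}-4-(triisopropylsilyloxy)benzoate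
Product: 22 methyl 3-{(2R,3R,6R,7R)-6-hydroxy-4-methoxy-7-(3-phenylpropanoyl)-2-[2-(triethylsilyloxy)propan-2-yl]-2,3,6,7-tetrahydro-1-benzofuran-3-yl}-4-(triisopropylsilyloxy)benzoate
Conditions: second-generation Hoveyda–Grubbs catalyst, (H2IMes)Cl2Ru=CH(C6H4-2-OiPr) (10 mol %), CH2Cl2 (2 mM), 40 °C
Reagents that add atoms: none
Why: Enol ether–olefin ring-closing metathesis, in which ruthenium loads onto the monosubstituted vinyl group, closes onto the CH2 terminus of the 1-methoxyvinyl group to form C4=C5 and the six-membered ring B, and expels ethene under neutral conditions that touch no stereocentre.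

Step 12
Reactants: 22 methyl 3-{(2R,3R,6R,7R)-6-hydroxy-4-methoxy-7-(3-phenylpropanoyl)-2-[2-(triethylsilyloxy)propan-2-yl]-2,3,6,7-tetrahydro-1-benzofuran-3-yl}-4-(triisopropylsilyloxy)benzoate
Product: 23 methyl 4-hydroxy-3-[(2R,3R,6R,7R)-6-hydroxy-2-(2-hydroxypropan-2-yl)-4-methoxy-7-(3-phenylpropanoyl)-2,3,6,7-tetrahydro-1-benzofuran-3-yl]benzoate
Conditions: TBAF, AcOH (1:1), THF, 0 °C to rt
Reagents that add atoms: none
Why: Fluoride-induced desilylation buffered with acetic acid cleaves the aryl TIPS and tertiary TES ethers close to neutrality, which should avoid both E1cB loss of the C6 hydroxyl group (aromatisation of ring B) and hydrolysis of the dienol ether.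

Compound list
1 | 5-bromo-2-hydroxybenzaldehyde | O=Cc1cc(Br)ccc1O | starting material
2 | 5-bromo-2-(triisopropylsilyloxy)benzaldehyde | O=Cc1cc(Br)ccc1O[Si](C(C)C)(C(C)C)C(C)C | intermediate
3 | methyl acetoacetate | COC(=O)CC(C)=O | starting material
4 | methyl (Z)-2-[5-bromo-2-(triisopropylsilyloxy)benzylidene]-3-oxobutanoate | CC(=O)/C(C(=O)OC)=C/c1cc(Br)ccc1O[Si](C(C)C)(C(C)C)C(C)C | intermediate
5 | chloroacetone | CC(=O)CCl | starting material
6 | N-acetonyl-9-O-methylquinidinium chloride (not isolated) | C=C[C@H]1C[N@+]2(CC(C)=O)CC[C@H]1C[C@@H]2[C@@H](OC)c1ccnc2ccc(OC)cc12.[Cl-] | intermediate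
7 | methyl (2R,3R)-2-acetyl-3-[5-bromo-2-(triisopropylsilyloxy)phenyl]-5-methyl-2,3-dihydrofuran-4-carboxylate (trans) | Brc1ccc(O[Si](C(C)C)(C(C)C)C(C)C)c([C@@H]2C(C(=O)OC)=C(C)O[C@H]2C(C)=O)c1 | intermediate
8 | methyl (2R,3R)-3-[5-bromo-2-(triisopropylsilyloxy)phenyl]-2-(2-hydroxypropan-2-yl)-5-methyl-2,3-dihydrofuran-4-carboxylate | Brc1ccc(O[Si](C(C)C)(C(C)C)C(C)C)c([C@@H]2C(C(=O)OC)=C(C)O[C@H]2C(C)(C)O)c1 | intermediate
9 | methyl (2R,3R)-3-[5-bromo-2-(triisopropylsilyloxy)phenyl]-5-methyl-2-[2-(triethylsilyloxy)propan-2-yl]-2,3-dihydrofuran-4-carboxylate | Brc1ccc(O[Si](C(C)C)(C(C)C)C(C)C)c([C@@H]2C(C(=O)OC)=C(C)O[C@H]2C(C)(C)O[Si](CC)(CC)CC)c1 | intermediate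
10 | 3-phenylpropanal | O=CCCc1ccccc1 | starting material
11 | lithium dienolate of 9 (exocyclic methylene at C7a, ester enolate at C3a; not isolated) | Brc1ccc(O[Si](C(C)C)(C(C)C)C(C)C)c([C@@H]2C(=C([O-])OC)C(=C)O[C@H]2C(C)(C)O[Si](CC)(CC)CC)c1.[Li+] | intermediate
12 | lithium aldolate from 11 and 10 (both carbinol epimers; not isolated) | Brc1ccc(O[Si](C(C)C)(C(C)C)C(C)C)c([C@@H]2C(C(=O)OC)=C(CC([O-])CCc3ccccc3)O[C@H]2C(C)(C)O[Si](CC)(CC)CC)c1.[Li+] | intermediate
13 | methyl (2R,3R)-3-[5-bromo-2-(triisopropylsilyloxy)phenyl]-5-[4-phenyl-2-(trimethylsilyloxy)butyl]-2-[2-(triethylsilyloxy)propan-2-yl]-2,3-dihydrofuran-4-carboxylate (both carbinol epimers) | Brc1ccc(O[Si](C(C)C)(C(C)C)C(C)C)c([C@@H]2C(C(=O)OC)=C(CC(O[Si](C)(C)C)CCc3ccccc3)O[C@H]2C(C)(C)O[Si](CC)(CC)CC)c1 | intermediate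
14 | (2R,3R)-3-[5-bromo-2-(triisopropylsilyloxy)phenyl]-4-(1-methoxyvinyl)-5-[4-phenyl-2-(trimethylsilyloxy)butyl]-2-[2-(triethylsilyloxy)propan-2-yl]-2,3-dihydrofuran (both carbinol epimers) | Brc1ccc(O[Si](C(C)C)(C(C)C)C(C)C)c([C@@H]2C(C(=C)OC)=C(CC(O[Si](C)(C)C)CCc3ccccc3)O[C@H]2C(C)(C)O[Si](CC)(CC)CC)c1 | intermediate
15 | methyl 3-{(2R,3R)-4-(1-methoxyvinyl)-5-[4-phenyl-2-(trimethylsilyloxy)butyl]-2-[2-(triethylsilyloxy)propan-2-yl]-2,3-dihydrofuran-3-yl}-4-(triisopropylsilyloxy)benzoate (not isolated) | COC(=O)c1ccc(O[Si](C(C)C)(C(C)C)C(C)C)c([C@@H]2C(C(=C)OC)=C(CC(O[Si](C)(C)C)CCc3ccccc3)O[C@H]2C(C)(C)O[Si](CC)(CC)CC)c1 | intermediate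
16 | methyl 3-{(2R,3R)-5-(2-hydroxy-4-phenylbutyl)-4-(1-methoxyvinyl)-2-[2-(triethylsilyloxy)propan-2-yl]-2,3-dihydrofuran-3-yl}-4-(triisopropylsilyloxy)benzoate (both carbinol epimers) | COC(=O)c1ccc(O[Si](C(C)C)(C(C)C)C(C)C)c([C@@H]2C(C(=C)OC)=C(CC(O)CCc3ccccc3)O[C@H]2C(C)(C)O[Si](CC)(CC)CC)c1 | intermediate
17 | methyl 3-{(2R,3R)-4-(1-methoxyvinyl)-5-(2-oxo-4-phenylbutyl)-2-[2-(triethylsilyloxy)propan-2-yl]-2,3-dihydrofuran-3-yl}-4-(triisopropylsilyloxy)benzoate | COC(=O)c1ccc(O[Si](C(C)C)(C(C)C)C(C)C)c([C@@H]2C(C(=C)OC)=C(CC(=O)CCc3ccccc3)O[C@H]2C(C)(C)O[Si](CC)(CC)CC)c1 | intermediate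
18 | acrolein | C=CC=O | starting material
19 | (Z)-diisopinocampheylboron enolate of 17, enolised toward C7 (not isolated) | COC(=O)c1ccc(O[Si](C(C)C)(C(C)C)C(C)C)c([C@@H]2C(C(=C)OC)=C(O[C@H]2C(C)(C)O[Si](CC)(CC)CC)/C=C(\OB([C@@H]3C[C@@H]4C[C@@H](C4(C)C)[C@H]3C)[C@@H]3C[C@@H]4C[C@@H](C4(C)C)[C@H]3C)CCc2ccccc2)c1 | intermediate
20 | diisopinocampheylboron aldolate of 21 (not isolated) | COC(=O)c1ccc(O[Si](C(C)C)(C(C)C)C(C)C)c([C@@H]2C(C(=C)OC)=C(O[C@H]2C(C)(C)O[Si](CC)(CC)CC)[C@H](C(=O)CCc2ccccc2)[C@H](OB([C@@H]3C[C@@H]4C[C@@H](C4(C)C)[C@H]3C)[C@@H]3C[C@@H]4C[C@@H](C4(C)C)[C@H]3C)C=C)c1 | intermediate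
21 | methyl 3-{(2R,3R)-5-[(3R,4R)-3-hydroxy-5-oxo-7-phenylhept-1-en-4-yl]-4-(1-methoxyvinyl)-2-[2-(triethylsilyloxy)propan-2-yl]-2,3-dihydrofuran-3-yl}-4-(triisopropylsilyloxy)benzoate (6,7-syn) | COC(=O)c1ccc(O[Si](C(C)C)(C(C)C)C(C)C)c([C@@H]2C(C(=C)OC)=C(O[C@H]2C(C)(C)O[Si](CC)(CC)CC)[C@H](C(=O)CCc2ccccc2)[C@H](O)C=C)c1 | intermediate
22 | methyl 3-{(2R,3R,6R,7R)-6-hydroxy-4-methoxy-7-(3-phenylpropanoyl)-2-[2-(triethylsilyloxy)propan-2-yl]-2,3,6,7-tetrahydro-1-benzofuran-3-yl}-4-(triisopropylsilyloxy)benzoate | COC(=O)c1ccc(O[Si](C(C)C)(C(C)C)C(C)C)c([C@@H]2C3=C(O[C@H]2C(C)(C)O[Si](CC)(CC)CC)[C@H](C(=O)CCc2ccccc2)[C@H](O)C=C3OC)c1 | intermediate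
23 | methyl 4-hydroxy-3-[(2R,3R,6R,7R)-6-hydroxy-2-(2-hydroxypropan-2-yl)-4-methoxy-7-(3-phenylpropanoyl)-2,3,6,7-tetrahydro-1-benzofuran-3-yl]benzoate | COC(=O)c1ccc(O)c([C@@H]2C3=C(O[C@H]2C(C)(C)O)[C@H](C(=O)CCc2ccccc2)[C@H](O)C=C3OC)c1 | target

Total step count: 12. Longest linear sequence: 12 steps (1 to 23).

Steps most likely to fail

Step 10.
- What may go wrong: enolisation toward the phenethyl CH2 group instead of C7; attack of the electron-rich methoxydiene on boron-activated acrolein; base-induced drift of the β,γ-unsaturated ketone into conjugation; insufficient facial selectivity of the bulky enolate.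
- Fallback: the α′ side of the ketone is blocked as an sp2 carbon. Setting out from 9, the vinylogous aldol/silylation is run with (E)-cinnamaldehyde in place of 10 and should give the allylic trimethylsilyl ether F1.
- Cp2TiMe2 then gives the methoxydiene F2, methoxycarbonylation gives the aryl ester F3, and carbonate-catalysed methanolysis gives the allylic alcohol F4.
- MnO2 in CH2Cl2 oxidises F4 under neutral conditions to the styryl ketone F5, which can be enolised only at C7.
- The (−)-Ipc2BOTf aldol reaction with 18 gives the syn adduct F6. Conjugate reduction of the cinnamoyl double bond with [(Ph3P)CuH]6 in wet toluene comes back to the route at 21.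

Step 7.
- What may go wrong: the titanium methylidene may decay faster than it adds to the electron-rich ester carbonyl group, which is flanked by the C3 aryl group and the C7 chain; the diene may also hydrolyse while the titanium residues are removed.
- Fallback without titanium and heat: setting out from 13, MeNH(OMe)·HCl/iPrMgCl converts the ester into the Weinreb amide F7, and MeMgBr gives the methyl ketone F8, a vinylogous ester.
- The kinetic cross-conjugated potassium enolate of F8 (KHMDS, THF–DMPU, −78 °C) is O-methylated with MeOTf. This comes back to the route at 14.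

Step 11.
- What may go wrong: the alkylidene formed next to the free hydroxyl and keto groups may be held by chelation and decay to hydride species that isomerise the allylic alcohol; closure onto the hindered 1,1-disubstituted enol ether may be slow; heating may cause loss of water with aromatisation.
- Fallback with a masked carbinol: setting out from 21, TESOTf/2,6-lutidine at −78 °C gives the C6 triethylsilyl ether F9. F9 cannot isomerise or dehydrate and tolerates the same ruthenium catalyst in toluene at 80 °C, giving the tris-silylated bicycle F10.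
- Buffered fluoride (TBAF/AcOH) then removes all three silyl groups and comes back to the route at 23.

Further compounds
F1 | step 10 | methyl (2R,3R)-3-[5-bromo-2-(triisopropylsilyloxy)phenyl]-5-[(E)-4-phenyl-2-(trimethylsilyloxy)but-3-enyl]-2-[2-(triethylsilyloxy)propan-2-yl]-2,3-dihydrofuran-4-carboxylate | Brc1ccc(O[Si](C(C)C)(C(C)C)C(C)C)c([C@@H]2C(C(=O)OC)=C(CC(O[Si](C)(C)C)/C=C/c3ccccc3)O[C@H]2C(C)(C)O[Si](CC)(CC)CC)c1
F2 | step 10 | (2R,3R)-3-[5-bromo-2-(triisopropylsilyloxy)phenyl]-4-(1-methoxyvinyl)-5-[(E)-4-phenyl-2-(trimethylsilyloxy)but-3-enyl]-2-[2-(triethylsilyloxy)propan-2-yl]-2,3-dihydrofuran | Brc1ccc(O[Si](C(C)C)(C(C)C)C(C)C)c([C@@H]2C(C(=C)OC)=C(CC(O[Si](C)(C)C)/C=C/c3ccccc3)O[C@H]2C(C)(C)O[Si](CC)(CC)CC)c1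
F3 | step 10 | methyl 3-{(2R,3R)-4-(1-methoxyvinyl)-5-[(E)-4-phenyl-2-(trimethylsilyloxy)but-3-enyl]-2-[2-(triethylsilyloxy)propan-2-yl]-2,3-dihydrofuran-3-yl}-4-(triisopropylsilyloxy)benzoate | COC(=O)c1ccc(O[Si](C(C)C)(C(C)C)C(C)C)c([C@@H]2C(C(=C)OC)=C(CC(O[Si](C)(C)C)/C=C/c3ccccc3)O[C@H]2C(C)(C)O[Si](CC)(CC)CC)c1
F4 | step 10 | methyl 3-{(2R,3R)-5-[(E)-2-hydroxy-4-phenylbut-3-enyl]-4-(1-methoxyvinyl)-2-[2-(triethylsilyloxy)propan-2-yl]-2,3-dihydrofuran-3-yl}-4-(triisopropylsilyloxy)benzoate | COC(=O)c1ccc(O[Si](C(C)C)(C(C)C)C(C)C)c([C@@H]2C(C(=C)OC)=C(CC(O)/C=C/c3ccccc3)O[C@H]2C(C)(C)O[Si](CC)(CC)CC)c1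
F5 | step 10 | methyl 3-{(2R,3R)-4-(1-methoxyvinyl)-5-[(E)-2-oxo-4-phenylbut-3-enyl]-2-[2-(triethylsilyloxy)propan-2-yl]-2,3-dihydrofuran-3-yl}-4-(triisopropylsilyloxy)benzoate | COC(=O)c1ccc(O[Si](C(C)C)(C(C)C)C(C)C)c([C@@H]2C(C(=C)OC)=C(CC(=O)/C=C/c3ccccc3)O[C@H]2C(C)(C)O[Si](CC)(CC)CC)c1
F6 | step 10 | methyl 3-{(2R,3R)-5-[(3R,4R,6E)-3-hydroxy-5-oxo-7-phenylhepta-1,6-dien-4-yl]-4-(1-methoxyvinyl)-2-[2-(triethylsilyloxy)propan-2-yl]-2,3-dihydrofuran-3-yl}-4-(triisopropylsilyloxy)benzoate | COC(=O)c1ccc(O[Si](C(C)C)(C(C)C)C(C)C)c([C@@H]2C(C(=C)OC)=C(O[C@H]2C(C)(C)O[Si](CC)(CC)CC)[C@H](C(=O)/C=C/c2ccccc2)[C@H](O)C=C)c1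
F7 | step 7 | (2R,3R)-3-[5-bromo-2-(triisopropylsilyloxy)phenyl]-N-methoxy-N-methyl-5-[4-phenyl-2-(trimethylsilyloxy)butyl]-2-[2-(triethylsilyloxy)propan-2-yl]-2,3-dihydrofuran-4-carboxamide | Brc1ccc(O[Si](C(C)C)(C(C)C)C(C)C)c([C@@H]2C(C(=O)N(C)OC)=C(CC(O[Si](C)(C)C)CCc3ccccc3)O[C@H]2C(C)(C)O[Si](CC)(CC)CC)c1
F8 | step 7 | 1-{(2R,3R)-3-[5-bromo-2-(triisopropylsilyloxy)phenyl]-5-[4-phenyl-2-(trimethylsilyloxy)butyl]-2-[2-(triethylsilyloxy)propan-2-yl]-2,3-dihydrofuran-4-yl}ethanone | Brc1ccc(O[Si](C(C)C)(C(C)C)C(C)C)c([C@@H]2C(C(C)=O)=C(CC(O[Si](C)(C)C)CCc3ccccc3)O[C@H]2C(C)(C)O[Si](CC)(CC)CC)c1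
F9 | step 11 | methyl 3-{(2R,3R)-4-(1-methoxyvinyl)-5-[(3R,4R)-5-oxo-7-phenyl-3-(triethylsilyloxy)hept-1-en-4-yl]-2-[2-(triethylsilyloxy)propan-2-yl]-2,3-dihydrofuran-3-yl}-4-(triisopropylsilyloxy)benzoate | COC(=O)c1ccc(O[Si](C(C)C)(C(C)C)C(C)C)c([C@@H]2C(C(=C)OC)=C(O[C@H]2C(C)(C)O[Si](CC)(CC)CC)[C@H](C(=O)CCc2ccccc2)[C@H](O[Si](CC)(CC)CC)C=C)c1
F10 | step 11 | methyl 3-{(2R,3R,6R,7R)-4-methoxy-7-(3-phenylpropanoyl)-6-(triethylsilyloxy)-2-[2-(triethylsilyloxy)propan-2-yl]-2,3,6,7-tetrahydro-1-benzofuran-3-yl}-4-(triisopropylsilyloxy)benzoate | COC(=O)c1ccc(O[Si](C(C)C)(C(C)C)C(C)C)c([C@@H]2C3=C(O[C@H]2C(C)(C)O[Si](CC)(CC)CC)[C@H](C(=O)CCc2ccccc2)[C@H](O[Si](CC)(CC)CC)C=C3OC)c1
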